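## Plan

- The target is a 3,3''-biflavanone whose ketone carbons C4 and C4'' sit on the adjacent carbons C3 and C3''. Each ketone is bonded to an arene carbon ortho to an ether oxygen (C4a of ring A, C4a'' of ring D). The 2,3-trans/2'',3''-cis pattern is that of a syn addition of two acyl groups to a Z C3=C3'' alkene.
- After removing the protecting groups (5''-O-methyl, 5- and 7-O-benzyl), the retrosynthesis cuts C4a–C4, C4–C3, C3''–C4'' and C4''–C4a'' at once, with two CO as C4 and C4''. This leads to a (Z)-1,4-bis(4-methoxyphenyl)but-2-ene-1,4-diyl bis(aryl ether) carrying iodine on ring A and a pinacol boronate on ring D.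
- The alkene comes from an alkyne, the two C2–O and C2''–O bonds from Mitsunobu etherifications, and the C2–C3≡C3''–C2'' chain from two alkynylations of 4-methoxybenzaldehyde with trimethylsilylacetylene as the two-carbon unit.
- Forward order: C2 carbinol, ring A ether, C2'' carbinol, ring D ether, semihydrogenation, then ring C and ring F in one palladium/CO domino (ring C first), then deprotection.
- Stereochemistry: C2 and C2'' come from two catalyst-controlled alkynylations, each followed by a Mitsunobu inversion. C3 and C3'' come from the domino (syn addition to the Z-alkene, face chosen by C2).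

Key step: step 11

## Remarks

- Flavanone numbering is used: unit 1 is the 5,7-dihydroxy half (rings A and C, unprimed), unit 2 the 7-methoxy half (rings D and F, doubly primed).
- The CIP descriptor of a carbinol or ether carbon changes with the alkyne substituent (silylethynyl and internal alkynyl rank above aryl, ethynyl and alkenyl below) although the spatial arrangement does not.
- The ProPhenol antipode for steps 1 and 6 is specified by the sense required (Re-face addition to the aldehyde), which should be confirmed on the first carbinol.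
- The palladium intermediates of step 11 are drawn without the bisphosphine.

## Route

Step 1
Reactants: 1 4-methoxybenzaldehyde; 2 trimethylsilylacetylene
Product: 4 (S)-1-(4-methoxyphenyl)-3-(trimethylsilyl)prop-2-yn-1-ol, via methyl[(trimethylsilyl)ethynyl]zinc 3 (not isolated)
Conditions: 2 (3 equiv), Me2Zn (3 equiv), ProPhenol ligand (Re-face-selective antipode, 10 mol %), Ph3P=O (20 mol %), toluene, 0 °C; aq NH4Cl
Reagents that add atoms: none
Why: Catalytic asymmetric alkynylation of an aromatic aldehyde by an alkynylzinc species on the catalyst formed in situ from Me2Zn and ProPhenol is established for aryl aldehydes and silylacetylenes, and the ligand antipode is chosen so that the alkynyl group adds to the Re face, which sets the (S)-carbinol.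

Step 2
Reactants: 4 (S)-1-(4-methoxyphenyl)-3-(trimethylsilyl)prop-2-yn-1-ol
Product: 5 (R)-1-(4-methoxyphenyl)prop-2-yn-1-ol
Conditions: K2CO3 (0.2 equiv), MeOH, 0 → 20 °C
Reagents that add atoms: none
Why: Base-catalysed methanolysis of the C(sp)–Si bond (protodesilylation) should leave the carbinol untouched, the descriptor changing from S to R only because ethynyl ranks below aryl.

Step 3
Reactants: 6 phloroglucinol
Product: 7 3,5-bis(benzyloxy)phenol
Conditions: BnBr (2.0 equiv), K2CO3, DMF, 0 → 20 °C
Reagents that add atoms: benzyl bromide, BrCc1ccccc1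
Why: Williamson O-benzylation of the triphenol under statistical control is a documented entry to the dibenzyl ether, which should be separable by chromatography from the mono- and tribenzyl ethers (the phenol can also be purchased).

Step 4
Reactants: 7 3,5-bis(benzyloxy)phenol
Product: 8 3,5-bis(benzyloxy)-2-iodophenol
Conditions: I2 (1.0 equiv), NaHCO3, THF/H2O, 0 °C
Reagents that add atoms: iodine, II
Why: Electrophilic aromatic iodination of the phenolate should occur ortho to the hydroxyl group, as is usual for 3,5-dialkoxyphenols, because the position para to the hydroxyl lies between two benzyloxy groups and is the more hindered.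

Step 5
Reactants: 5 (R)-1-(4-methoxyphenyl)prop-2-yn-1-ol; 8 3,5-bis(benzyloxy)-2-iodophenol
Product: 9 1,5-bis(benzyloxy)-2-iodo-3-{[(1S)-1-(4-methoxyphenyl)prop-2-yn-1-yl]oxy}benzene
Conditions: PPh3, DIAD, toluene, −20 → 0 °C
Reagents that add atoms: none
Why: Mitsunobu etherification with the iodophenol should proceed by SN2 displacement of the oxyphosphonium ion with inversion (R alcohol to S ether, same priority order), the low temperature and non-polar solvent being chosen to hold back ionisation of the 4-methoxybenzylic, propargylic carbon.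

Step 6
Reactants: 9 1,5-bis(benzyloxy)-2-iodo-3-{[(1S)-1-(4-methoxyphenyl)prop-2-yn-1-yl]oxy}benzene; 1 4-methoxybenzaldehyde
Product: 11 (1S,4R)-4-[3,5-bis(benzyloxy)-2-iodophenoxy]-1,4-bis(4-methoxyphenyl)but-2-yn-1-ol, via alkynyl(methyl)zinc reagent 10 (not isolated)
Conditions: 1 (1.5 equiv), Me2Zn (3 equiv), ProPhenol ligand (same antipode as in step 1, 20 mol %), Ph3P=O (40 mol %), toluene, 0 °C; aq NH4Cl
Reagents that add atoms: none
Why: The same asymmetric alkynylation now uses the terminal alkyne of 9, whose aryl iodide and ethers are inert to Me2Zn, and the same ligand antipode should again direct Re-face addition so that the new (1S)-carbinol is set by the catalyst and not by the remote ether stereocentre.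

Step 7
Reactants: 12 3,5-dimethoxyphenol
Product: 13 2-iodo-3,5-dimethoxyphenol
Conditions: I2 (1.0 equiv), NaHCO3, THF/H2O, 0 °C
Reagents that add atoms: iodine, II
Why: Electrophilic aromatic iodination ortho to the phenol, as in step 4, should give the 2-iodo compound.

Step 8
Reactants: 13 2-iodo-3,5-dimethoxyphenol
Product: 14 3,5-dimethoxy-2-(4,4,5,5-tetramethyl-1,3,2-dioxaborolan-2-yl)phenol
Conditions: HBpin (3 equiv), Et3N (4 equiv), PdCl2(MeCN)2 (3 mol %), SPhos (12 mol %), 1,4-dioxane, 80 °C; aq NH4Cl
Reagents that add atoms: pinacolborane, CC1(C)OBOC1(C)C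
Why: Palladium-catalysed borylation of aryl halides with pinacolborane (Masuda borylation) with a bulky biarylphosphine is the established method for electron-rich, doubly ortho-substituted aryl halides, the phenol being carried as a transient O-boryl ether that should hydrolyse on work-up.

Step 9
Reactants: 11 (1S,4R)-4-[3,5-bis(benzyloxy)-2-iodophenoxy]-1,4-bis(4-methoxyphenyl)but-2-yn-1-ol; 14 3,5-dimethoxy-2-(4,4,5,5-tetramethyl-1,3,2-dioxaborolan-2-yl)phenol
Product: 15 2-[2-({(1R,4R)-4-[3,5-bis(benzyloxy)-2-iodophenoxy]-1,4-bis(4-methoxyphenyl)but-2-yn-1-yl}oxy)-4,6-dimethoxyphenyl]-4,4,5,5-tetramethyl-1,3,2-dioxaborolane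
Conditions: PPh3, DIAD, toluene, −20 → 0 °C
Reagents that add atoms: none
Why: The second Mitsunobu etherification should again invert the carbinol carbon by SN2 displacement (1S alcohol to 1R ether), so that both oxygenated carbons of the alkyne bis(aryl ether) are R.

Step 10
Reactants: 15 2-[2-({(1R,4R)-4-[3,5-bis(benzyloxy)-2-iodophenoxy]-1,4-bis(4-methoxyphenyl)but-2-yn-1-yl}oxy)-4,6-dimethoxyphenyl]-4,4,5,5-tetramethyl-1,3,2-dioxaborolane
Product: 16 2-[2-({(1S,2Z,4S)-4-[3,5-bis(benzyloxy)-2-iodophenoxy]-1,4-bis(4-methoxyphenyl)but-2-en-1-yl}oxy)-4,6-dimethoxyphenyl]-4,4,5,5-tetramethyl-1,3,2-dioxaborolane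
Conditions: H2 (1 atm), Pd/CaCO3 poisoned with Pb(OAc)2, quinoline, EtOAc, 20 °C, stopped after one equivalent of H2
Reagents that add atoms: none
Why: Lindlar semihydrogenation adds H2 syn on the poisoned palladium surface and should stop at the Z-alkene, with the aryl iodide, benzyl ethers and boronate expected to survive at one atmosphere when uptake is stopped after one equivalent.

Step 11
Reactants: 16 2-[2-({(1S,2Z,4S)-4-[3,5-bis(benzyloxy)-2-iodophenoxy]-1,4-bis(4-methoxyphenyl)but-2-en-1-yl}oxy)-4,6-dimethoxyphenyl]-4,4,5,5-tetramethyl-1,3,2-dioxaborolane; 17 carbon monoxide (two equivalents consumed)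
Product: 21 (2S,3R)-5,7-bis(benzyloxy)-3-[(2S,3S)-5,7-dimethoxy-2-(4-methoxyphenyl)-4-oxochroman-3-yl]-2-(4-methoxyphenyl)chroman-4-one, via ring A aroylpalladium iodide 18 (not isolated), via C3''-alkylpalladium iodide 19 (not isolated), via C4''-acylpalladium iodide 20 (not isolated)
Conditions: Pd(OAc)2 (10 mol %), 1,3-bis(diphenylphosphino)propane (dppp, 12 mol %), CO (20 bar), CsF (3 equiv), 1,4-dioxane (0.005 M), 70 °C
Reagents that add atoms: none
Why: Proposed new method: zerovalent palladium formed from Pd(OAc)2 and dppp should insert into the ring A C–I bond, CO should convert the arylpalladium into aroylpalladium 18, which adds syn across the Z C3=C3'' alkene to give the ketone-chelated alkylpalladium 19, a second CO should insert with retention to give acylpalladium 20, and fluoride-assisted transmetalation from the ring D boronate followed by reductive elimination ends the sequence. The closest known reactions are the cyclic acylpalladation of alkenes by acylpalladiums derived from o-iodoaryl alkenes with a second CO insertion and ester trapping, the acyl–alkene–CO propagation of CO/alkene copolymerisation on palladium–dppp catalysts, and the carbonylative Suzuki ketone synthesis with doubly ortho-substituted partners, but their merger into one domino with an intramolecular boronate terminus is new. Ring C closes by 6-exo-trig acylpalladation (C4a–C4, then C3–C4), and ring F closes at C4''–C4a'' by reductive elimination from a seven-membered acyl(aryl)palladacycle after CO insertion has formed C3''–C4''. C3 is set by the C2 stereocentre, because with C2–H eclipsing the Z-alkene to avoid allylic 1,3-strain the tethered aroyl group can reach only the alkene face that carries O1, which places the C3'' chain trans to the pseudo-equatorial C2 anisyl group; C3'' then follows from syn addition and retentive CO insertion, which is why unit 2 becomes 2'',3''-cis. The step needs CO insertion to outrun direct 5-exo Heck cyclisation of the arylpalladium and β-hydride or β-aryloxide elimination from 19, which the CO pressure, the five-membered C4=O→Pd chelate of 19 and the bidentate ligand should secure, and it needs the two halves to keep their roles, which the iodide on ring A and the boronate on ring D guarantee. High dilution should suppress intermolecular carbonylative coupling, and CsF as a weak anhydrous base should spare the enolisable centres C3 and C3''.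

Step 12
Reactants: 21 (2S,3R)-5,7-bis(benzyloxy)-3-[(2S,3S)-5,7-dimethoxy-2-(4-methoxyphenyl)-4-oxochroman-3-yl]-2-(4-methoxyphenyl)chroman-4-one
Product: 22 (2S,3R)-5,7-dihydroxy-3-[(2S,3S)-5-hydroxy-7-methoxy-2-(4-methoxyphenyl)-4-oxochroman-3-yl]-2-(4-methoxyphenyl)chroman-4-one (CNP0184936.3)
Conditions: BCl3 (8 equiv), pentamethylbenzene (6 equiv), CH2Cl2, −78 → 0 °C; aq NaHCO3
Reagents that add atoms: none
Why: Lewis acid ether cleavage with BCl3 should remove the 5''-methyl ether selectively through its chelate with the peri C4'' carbonyl and both benzyl ethers with pentamethylbenzene as a non-basic benzyl cation trap, while the non-chelated 7''- and anisyl methyl ethers and the four stereocentres are expected to survive at low temperature.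

## Compound list

1 | 4-methoxybenzaldehyde | COc1ccc(C=O)cc1 | starting material
2 | trimethylsilylacetylene | C#C[Si](C)(C)C | starting material
3 | methyl[(trimethylsilyl)ethynyl]zinc | C[Zn]C#C[Si](C)(C)C | intermediate
4 | (S)-1-(4-methoxyphenyl)-3-(trimethylsilyl)prop-2-yn-1-ol | COc1ccc(cc1)[C@H](O)C#C[Si](C)(C)C | intermediate
5 | (R)-1-(4-methoxyphenyl)prop-2-yn-1-ol | COc1ccc(cc1)[C@H](O)C#C | intermediate
6 | phloroglucinol | Oc1cc(O)cc(O)c1 | starting material
7 | 3,5-bis(benzyloxy)phenol | Oc1cc(OCc2ccccc2)cc(OCc2ccccc2)c1 | intermediate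
8 | 3,5-bis(benzyloxy)-2-iodophenol | Oc1cc(OCc2ccccc2)cc(OCc2ccccc2)c1I | intermediate
9 | 1,5-bis(benzyloxy)-2-iodo-3-{[(1S)-1-(4-methoxyphenyl)prop-2-yn-1-yl]oxy}benzene | COc1ccc(cc1)[C@@H](Oc1cc(OCc2ccccc2)cc(OCc2ccccc2)c1I)C#C | intermediate
10 | alkynyl(methyl)zinc reagent formed from 9 | C[Zn]C#C[C@H](Oc1cc(OCc2ccccc2)cc(OCc2ccccc2)c1I)c1ccc(OC)cc1 | intermediate
11 | (1S,4R)-4-[3,5-bis(benzyloxy)-2-iodophenoxy]-1,4-bis(4-methoxyphenyl)but-2-yn-1-ol | COc1ccc(cc1)[C@@H](Oc1cc(OCc2ccccc2)cc(OCc2ccccc2)c1I)C#C[C@@H](O)c1ccc(OC)cc1 | intermediate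
12 | 3,5-dimethoxyphenol | COc1cc(O)cc(OC)c1 | starting material
13 | 2-iodo-3,5-dimethoxyphenol | COc1cc(O)c(I)c(OC)c1 | intermediate
14 | 3,5-dimethoxy-2-(4,4,5,5-tetramethyl-1,3,2-dioxaborolan-2-yl)phenol | COc1cc(O)c(B2OC(C)(C)C(C)(C)O2)c(OC)c1 | intermediate
15 | 2-[2-({(1R,4R)-4-[3,5-bis(benzyloxy)-2-iodophenoxy]-1,4-bis(4-methoxyphenyl)but-2-yn-1-yl}oxy)-4,6-dimethoxyphenyl]-4,4,5,5-tetramethyl-1,3,2-dioxaborolane | COc1ccc(cc1)[C@@H](Oc1cc(OCc2ccccc2)cc(OCc2ccccc2)c1I)C#C[C@H](Oc1cc(OC)cc(OC)c1B1OC(C)(C)C(C)(C)O1)c1ccc(OC)cc1 | intermediate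
16 | 2-[2-({(1S,2Z,4S)-4-[3,5-bis(benzyloxy)-2-iodophenoxy]-1,4-bis(4-methoxyphenyl)but-2-en-1-yl}oxy)-4,6-dimethoxyphenyl]-4,4,5,5-tetramethyl-1,3,2-dioxaborolane | COc1ccc(cc1)[C@@H](Oc1cc(OCc2ccccc2)cc(OCc2ccccc2)c1I)/C=C\[C@H](Oc1cc(OC)cc(OC)c1B1OC(C)(C)C(C)(C)O1)c1ccc(OC)cc1 | intermediate
17 | carbon monoxide | [C-]#[O+] | starting material
18 | ring A aroylpalladium iodide formed from 16 by oxidative addition and CO insertion (dppp on palladium not drawn) | COc1ccc(cc1)[C@@H](Oc1cc(OCc2ccccc2)cc(OCc2ccccc2)c1C(=O)[Pd]I)/C=C\[C@H](Oc1cc(OC)cc(OC)c1B1OC(C)(C)C(C)(C)O1)c1ccc(OC)cc1 | intermediate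
19 | C3''-alkylpalladium iodide with ring C closed (dppp on palladium not drawn) | COc1ccc([C@H]2Oc3cc(OCc4ccccc4)cc(OCc4ccccc4)c3C(=O)[C@@H]2[C@@H]([C@H](Oc2cc(OC)cc(OC)c2B2OC(C)(C)C(C)(C)O2)c2ccc(OC)cc2)[Pd]I)cc1 | intermediate
20 | C4''-acylpalladium iodide after the second CO insertion (dppp on palladium not drawn) | COc1ccc([C@H]2Oc3cc(OCc4ccccc4)cc(OCc4ccccc4)c3C(=O)[C@@H]2[C@@H]([C@H](Oc2cc(OC)cc(OC)c2B2OC(C)(C)C(C)(C)O2)c2ccc(OC)cc2)C(=O)[Pd]I)cc1 | intermediate
21 | (2S,3R)-5,7-bis(benzyloxy)-3-[(2S,3S)-5,7-dimethoxy-2-(4-methoxyphenyl)-4-oxochroman-3-yl]-2-(4-methoxyphenyl)chroman-4-one | COc1ccc([C@H]2Oc3cc(OCc4ccccc4)cc(OCc4ccccc4)c3C(=O)[C@@H]2[C@@H]2C(=O)c3c(OC)cc(OC)cc3O[C@@H]2c2ccc(OC)cc2)cc1 | intermediate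
22 | (2S,3R)-5,7-dihydroxy-3-[(2S,3S)-5-hydroxy-7-methoxy-2-(4-methoxyphenyl)-4-oxochroman-3-yl]-2-(4-methoxyphenyl)chroman-4-one (CNP0184936.3) | COc1ccc([C@H]2Oc3cc(O)cc(O)c3C(=O)[C@@H]2[C@@H]2C(=O)c3c(O)cc(OC)cc3O[C@@H]2c2ccc(OC)cc2)cc1 | target

## Step count

Total: 12 steps. Longest linear sequence: 8 steps (steps 1, 2, 5, 6, 9, 10, 11, 12 from 4-methoxybenzaldehyde; equally 3, 4, 5, 6, 9, 10, 11, 12 from phloroglucinol).

## Steps most likely to fail

**Step 11 (proposed new method).** Several processes can divert the domino: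
- carbopalladation before CO uptake (5-exo Heck closure of the arylpalladium);
- β-hydride or β-aryloxide elimination from the C3'' alkylpalladium before the second CO inserts;
- ionisation of the allylic aryl ethers by zerovalent palladium;
- slow transmetalation of the doubly ortho-substituted boronate, with protodeboronation;
- base-induced epimerisation at C3 or C3''.

The fallback separates the termination from the ring C closure and closes ring F by an electrophilic acylation that needs no boron. It leaves the route at alcohol 11 and phenol 12. Mitsunobu etherification of 11 with 12 (PPh3, DIAD, toluene) should give the boron-free alkyne bis(aryl ether) F1. Semihydrogenation as in step 10 should give the Z-alkene F2. The known cyclic acylpalladation–methoxycarbonylation (PdCl2(PPh3)2, CO 40 bar, MeOH, Et3N, MeCN/toluene, 100 °C) should close ring C with the same facial control and give the keto methyl ester F3, methanol trapping the second acylpalladium. Me3SnOH in 1,2-dichloroethane should free the carboxylic acid F4 without epimerising C3''. Trifluoroacetic anhydride in CH2Cl2 at 0 °C should convert it into the mixed trifluoroacetic anhydride F5. Intramolecular Friedel–Crafts acylation of the phloroglucinol-type ring D, whose two positions ortho to O1'' are equivalent, then closes ring F and returns to 21.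

**Step 9.** The oxyphosphonium ion of the 4-methoxybenzylic, propargylic alcohol may ionise, which would erode the configuration at C2'' and allow C-alkylation of the electron-rich phenol. The hindered ortho-boryl phenol slows the SN2 path and makes this more likely; the same concern applies to step 5 and the same remedy would serve there. The fallback mutes the donor during the substitution and sets out from 9 and 14. 4-Hydroxybenzaldehyde is pivaloylated (PivCl, Et3N, CH2Cl2) to 4-formylphenyl pivalate F6, which replaces 1 in the alkynylation of 9 under the step 6 conditions and should give the (1S)-carbinol pivalate F7. Its Mitsunobu reaction with 14 should then proceed with clean inversion to the pivaloyloxyphenyl bis(aryl ether) F8. Methanolysis (K2CO3, MeOH, 0 °C) should give the phenol F9, and O-methylation (MeI, K2CO3, acetone) returns to 15.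

**Step 10.** Hydrogenation may run on to the alkane, cleave the aryl iodide or the newly allylic and benzylic C–O bonds, or stall at the hindered alkyne. The fallback replaces catalytic hydrogenation by stoichiometric syn-hydrometalation and protodemetalation, starting from 15. Dicyclohexylborane in THF at 0 °C should add syn and give the two regioisomeric alkenylboranes, the C3-borylated alkenylborane F10 and the C3''-borylated alkenylborane F11. Protonolysis of both with acetic acid, with retention at the alkenyl carbon, converges on the Z-alkene 16.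

## Further compounds

F1 | step 11 | 1,5-bis(benzyloxy)-3-{[(1R,4R)-4-(3,5-dimethoxyphenoxy)-1,4-bis(4-methoxyphenyl)but-2-yn-1-yl]oxy}-2-iodobenzene | COc1ccc(cc1)[C@@H](Oc1cc(OCc2ccccc2)cc(OCc2ccccc2)c1I)C#C[C@H](Oc1cc(OC)cc(OC)c1)c1ccc(OC)cc1
F2 | step 11 | 1,5-bis(benzyloxy)-3-{[(1S,2Z,4S)-4-(3,5-dimethoxyphenoxy)-1,4-bis(4-methoxyphenyl)but-2-en-1-yl]oxy}-2-iodobenzene | COc1ccc(cc1)[C@@H](Oc1cc(OCc2ccccc2)cc(OCc2ccccc2)c1I)/C=C\[C@H](Oc1cc(OC)cc(OC)c1)c1ccc(OC)cc1
F3 | step 11 | methyl 2-[5,7-bis(benzyloxy)-2-(4-methoxyphenyl)-4-oxochroman-3-yl]-3-(3,5-dimethoxyphenoxy)-3-(4-methoxyphenyl)propanoate with the C2, C3, C3'' and C2'' configurations of 21 | COc1ccc([C@H]2Oc3cc(OCc4ccccc4)cc(OCc4ccccc4)c3C(=O)[C@@H]2[C@@H]([C@H](Oc2cc(OC)cc(OC)c2)c2ccc(OC)cc2)C(=O)OC)cc1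
F4 | step 11 | 2-[5,7-bis(benzyloxy)-2-(4-methoxyphenyl)-4-oxochroman-3-yl]-3-(3,5-dimethoxyphenoxy)-3-(4-methoxyphenyl)propanoic acid with the configurations of F3 | COc1ccc([C@H]2Oc3cc(OCc4ccccc4)cc(OCc4ccccc4)c3C(=O)[C@@H]2[C@@H]([C@H](Oc2cc(OC)cc(OC)c2)c2ccc(OC)cc2)C(=O)O)cc1
F5 | step 11 | mixed trifluoroacetic anhydride of acid F4 | COc1ccc([C@H]2Oc3cc(OCc4ccccc4)cc(OCc4ccccc4)c3C(=O)[C@@H]2[C@@H]([C@H](Oc2cc(OC)cc(OC)c2)c2ccc(OC)cc2)C(=O)OC(=O)C(F)(F)F)cc1
F6 | step 9 | 4-formylphenyl pivalate | CC(C)(C)C(=O)Oc1ccc(C=O)cc1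
F7 | step 9 | 4-{(1S,4R)-4-[3,5-bis(benzyloxy)-2-iodophenoxy]-1-hydroxy-4-(4-methoxyphenyl)but-2-yn-1-yl}phenyl pivalate | COc1ccc(cc1)[C@@H](Oc1cc(OCc2ccccc2)cc(OCc2ccccc2)c1I)C#C[C@@H](O)c1ccc(OC(=O)C(C)(C)C)cc1
F8 | step 9 | 4-{(1R,4R)-4-[3,5-bis(benzyloxy)-2-iodophenoxy]-1-[3,5-dimethoxy-2-(4,4,5,5-tetramethyl-1,3,2-dioxaborolan-2-yl)phenoxy]-4-(4-methoxyphenyl)but-2-yn-1-yl}phenyl pivalate | COc1ccc(cc1)[C@@H](Oc1cc(OCc2ccccc2)cc(OCc2ccccc2)c1I)C#C[C@H](Oc1cc(OC)cc(OC)c1B1OC(C)(C)C(C)(C)O1)c1ccc(OC(=O)C(C)(C)C)cc1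
F9 | step 9 | 4-{(1R,4R)-4-[3,5-bis(benzyloxy)-2-iodophenoxy]-1-[3,5-dimethoxy-2-(4,4,5,5-tetramethyl-1,3,2-dioxaborolan-2-yl)phenoxy]-4-(4-methoxyphenyl)but-2-yn-1-yl}phenol | COc1ccc(cc1)[C@@H](Oc1cc(OCc2ccccc2)cc(OCc2ccccc2)c1I)C#C[C@H](Oc1cc(OC)cc(OC)c1B1OC(C)(C)C(C)(C)O1)c1ccc(O)cc1
F10 | step 10 | alkenyl(dicyclohexyl)borane from syn-hydroboration of 15 with boron on C3 (ring A side) and the two oxygenated carbons cis | COc1ccc(cc1)[C@@H](Oc1cc(OCc2ccccc2)cc(OCc2ccccc2)c1I)/C(B(C1CCCCC1)C1CCCCC1)=C\[C@H](Oc1cc(OC)cc(OC)c1B1OC(C)(C)C(C)(C)O1)c1ccc(OC)cc1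
F11 | step 10 | alkenyl(dicyclohexyl)borane from syn-hydroboration of 15 with boron on C3'' (ring D side) and the two oxygenated carbons cis | COc1ccc(cc1)[C@@H](Oc1cc(OCc2ccccc2)cc(OCc2ccccc2)c1I)/C=C(B(C1CCCCC1)C1CCCCC1)\[C@H](Oc1cc(OC)cc(OC)c1B1OC(C)(C)C(C)(C)O1)c1ccc(OC)cc1
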